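**Retrosynthetic overview**
1. Target ⇐ lipase-mediated acetylation of the two primary OH groups (two C–O bonds) of the free tetraol ⇐ LiAlH4 opening of an all-trans aryltetralin lactone.
2. Aryltetralin lactone (carbocyclic ring B) ⇐ one-flask aldol/Friedel–Crafts annulation of an (R)-β-benzyl-γ-butyrolactone with syringaldehyde; C-1 and C-2 follow from C-3.
3. (R)-Lactone ⇐ key bond O–CH2: enantioselective Baeyer–Villiger desymmetrisation of a prochiral 3-benzylcyclobutanone, the only step under external chirality control.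
4. Cyclobutanone ⇐ keteniminium [2+2] cycloaddition of eugenol pivalate with N,N-dimethylacetamide; eugenol and syringaldehyde supply both aromatic rings.
5. Ring order: cyclobutanone → γ-lactone (oxygen insertion) → ring B → lactone opened.

Assumption: the ligand antipode (from L- or D-pipecolic acid) that gives the R lactone in step 3 is fixed by one test run against the known sign of rotation of (R)-β-benzyl-γ-butyrolactones; compounds 1, 3 and 7 are bought.

The target is the (1S,2R,3R) all-trans isomer (aryl at C-1 trans to CH2OAc at C-2, which is trans to CH2OAc at C-3).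

**Step 1**
Reactants: 1 eugenol (4-allyl-2-methoxyphenol)
Product: 2 4-allyl-2-methoxyphenyl 2,2-dimethylpropanoate (eugenol pivalate)
Conditions: PivCl (1.1 equiv), Et3N, DMAP (5 mol %), CH2Cl2, 0 °C → rt
Reagents that add atoms: pivaloyl chloride, CC(C)(C)C(=O)Cl
Why: DMAP-catalysed O-acylation of the phenol; the pivalate has no α-hydrogen, withstands Tf2O, peracid and silyl triflate, and is removed by the hydride of step 5 without a step of its own.

**Step 2**
Reactants: 2 eugenol pivalate; 3 N,N-dimethylacetamide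
Product: 5 2-methoxy-4-[(3-oxocyclobutyl)methyl]phenyl 2,2-dimethylpropanoate, via cyclobutaniminium triflate 4 (not isolated)
Conditions: Tf2O (1.3 equiv), 2,4,6-collidine (1.3 equiv), ClCH2CH2Cl, −15 °C → 80 °C; then H2O, 80 °C
Reagents that add atoms: water, O
Why: Ghosez keteniminium [2+2] cycloaddition, in which the keteniminium ion made in the flask from 3 is attacked by the terminal CH2 of the allyl group so that the benzylic substituent ends at C-3, and hydrolysis of iminium salt 4 gives the achiral (prochiral) cyclobutanone; the acyloxy-substituted arene is too electron-poor to compete by Friedel–Crafts acylation.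

**Step 3**
Reactants: 5 the cyclobutanone
Product: 6 2-methoxy-4-{[(3R)-5-oxooxolan-3-yl]methyl}phenyl 2,2-dimethylpropanoate
Conditions: Sc(OTf)3 (5 mol %), chiral N,N′-dioxide ligand (pipecolic acid-derived, 2,6-diisopropylanilide arms, 6 mol %), m-CPBA (1.2 equiv), EtOAc, −20 °C
Reagents that add atoms: m-CPBA (3-chloroperoxybenzoic acid), OOC(=O)c1cccc(Cl)c1
Why: Catalytic enantioselective Baeyer–Villiger oxidation (desymmetrisation), in which the chiral Sc(OTf)3 complex binds the ketone–peracid adduct and lets only one of the two enantiotopic CH2 groups migrate to oxygen, so the new O–CH2 bond fixes the future C-3 as R (about 90 % ee is typical for 3-substituted cyclobutanones and can be raised by crystallising 12 or 13).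

**Step 4**
Reactants: 6 the (R)-lactone; 7 syringaldehyde (4-hydroxy-3,5-dimethoxybenzaldehyde)
Product: 12 (3aR,9S,9aR)-9-(4-hydroxy-3,5-dimethoxyphenyl)-6-methoxy-1-oxo-1,3,3a,4,9,9a-hexahydronaphtho[2,3-c]furan-7-yl 2,2-dimethylpropanoate, via O-silylated syringaldehyde 8 (not isolated), via ketene silyl acetal 9 (not isolated), via bis-silyl aldol adduct 10 (not isolated), via O-silyl aryltetralin lactone 11 (not isolated)
Conditions: i-Pr2NEt (2.3 equiv), Me3SiOTf (4 equiv), CH2Cl2 (0.05 M), −20 °C → rt; then 1 M HCl, THF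
Reagents that add atoms: none
Why: Proposed new method: a one-flask enolise–aldol–ionise–cyclise annulation of an unactivated γ-lactone with a free hydroxybenzaldehyde, in which amine/Me3SiOTf silylates the phenol of 7 (8) and soft-enolises 6 to ketene silyl acetal 9, surplus Me3SiOTf catalyses a Mukaiyama aldol addition of 9 to 8 on the face anti to the C-4 benzyl group (sets C-2 trans to C-3) to give 10, the same Lewis acid ionises the benzylic OSiMe3 group of 10 (para to a silyloxy donor) to a p-quinone-methide-type cation that the tethered arene captures para to its OMe group through a half-chair transition state holding the aryl group pseudo-equatorial (sets C-1 trans to C-2) to give 11, and aqueous acid frees the phenol; the closest known reaction types are the one-pot amine/Me3SiOTf enol silane formation–Mukaiyama aldol addition of ketones and thioesters and the two-step lithium enolate aldol/TFA Friedel–Crafts cyclisation of podorhizol-type hydroxy lactones, which gives the same all-trans ring fusion.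

**Step 5**
Reactants: 12 the aryltetralin lactone
Product: 13 (6R,7R,8S)-8-(4-hydroxy-3,5-dimethoxyphenyl)-6,7-bis(hydroxymethyl)-3-methoxy-5,6,7,8-tetrahydronaphthalen-2-ol
Conditions: LiAlH4 (4 equiv), THF, 0 °C → reflux; then 1 M HCl
Reagents that add atoms: none
Why: Hydride reduction of the lactone to the 1,4-diol with reductive cleavage of the aryl pivalate in the same operation; reduction is faster than enolisation at C-9a, so no stereocentre is touched, as in the classical conversion of conidendrin-type lactones into isolariciresinol-type diols.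

**Step 6**
Reactants: 13 the tetraol
Product: 14 [(1S,2R,3R)-7-hydroxy-1-(4-hydroxy-3,5-dimethoxyphenyl)-6-methoxy-1,2,3,4-tetrahydronaphthalene-2,3-diyl]bis(methylene) diacetate (CNP0265800.1)
Conditions: Candida antarctica lipase B (immobilised), vinyl acetate (6 equiv), THF, 40 °C
Reagents that add atoms: vinyl acetate, CC(=O)OC=C
Why: Lipase-catalysed irreversible transesterification, in which the acetyl-enzyme acylates primary aliphatic alcohols but does not accept phenols, so both CH2OH groups are acetylated while both ArOH groups stay free, and the released vinyl alcohol tautomerises to acetaldehyde.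

**Compound list**
1 | eugenol (4-allyl-2-methoxyphenol) | C=CCc1ccc(O)c(OC)c1 | starting material
2 | 4-allyl-2-methoxyphenyl 2,2-dimethylpropanoate | C=CCc1ccc(OC(=O)C(C)(C)C)c(OC)c1 | intermediate
3 | N,N-dimethylacetamide | CC(=O)N(C)C | starting material
4 | N-{3-[3-methoxy-4-(pivaloyloxy)benzyl]cyclobutylidene}-N-methylmethanaminium trifluoromethanesulfonate | C[N+](C)=C1CC(Cc2ccc(OC(=O)C(C)(C)C)c(OC)c2)C1.[O-]S(=O)(=O)C(F)(F)F | intermediate
5 | 2-methoxy-4-[(3-oxocyclobutyl)methyl]phenyl 2,2-dimethylpropanoate (achiral) | O=C1CC(Cc2ccc(OC(=O)C(C)(C)C)c(OC)c2)C1 | intermediate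
6 | 2-methoxy-4-{[(3R)-5-oxooxolan-3-yl]methyl}phenyl 2,2-dimethylpropanoate | O=C1C[C@@H](Cc2ccc(OC(=O)C(C)(C)C)c(OC)c2)CO1 | intermediate
7 | syringaldehyde (4-hydroxy-3,5-dimethoxybenzaldehyde) | COc1cc(C=O)cc(OC)c1O | starting material
8 | 3,5-dimethoxy-4-(trimethylsilyloxy)benzaldehyde | COc1cc(C=O)cc(OC)c1O[Si](C)(C)C | intermediate
9 | 2-methoxy-4-{[(3R)-5-(trimethylsilyloxy)-2,3-dihydrofuran-3-yl]methyl}phenyl 2,2-dimethylpropanoate | C[Si](C)(C)OC1=C[C@@H](Cc2ccc(OC(=O)C(C)(C)C)c(OC)c2)CO1 | intermediate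
10 | (3S,4R)-3-{[3,5-dimethoxy-4-(trimethylsilyloxy)phenyl](trimethylsilyloxy)methyl}-4-[3-methoxy-4-(pivaloyloxy)benzyl]dihydrofuran-2(3H)-one (both carbinol epimers) | COc1cc(cc(OC)c1O[Si](C)(C)C)C(O[Si](C)(C)C)[C@@H](C(=O)OC1)[C@H]1Cc1ccc(OC(=O)C(C)(C)C)c(OC)c1 | intermediate
11 | (3aR,9S,9aR)-9-[3,5-dimethoxy-4-(trimethylsilyloxy)phenyl]-6-methoxy-1-oxo-1,3,3a,4,9,9a-hexahydronaphtho[2,3-c]furan-7-yl 2,2-dimethylpropanoate | COc1cc2c(cc1OC(=O)C(C)(C)C)[C@H](c1cc(OC)c(O[Si](C)(C)C)c(OC)c1)[C@@H](C(=O)OC3)[C@H]3C2 | intermediate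
12 | (3aR,9S,9aR)-9-(4-hydroxy-3,5-dimethoxyphenyl)-6-methoxy-1-oxo-1,3,3a,4,9,9a-hexahydronaphtho[2,3-c]furan-7-yl 2,2-dimethylpropanoate | COc1cc2c(cc1OC(=O)C(C)(C)C)[C@H](c1cc(OC)c(O)c(OC)c1)[C@@H](C(=O)OC3)[C@H]3C2 | intermediate
13 | (6R,7R,8S)-8-(4-hydroxy-3,5-dimethoxyphenyl)-6,7-bis(hydroxymethyl)-3-methoxy-5,6,7,8-tetrahydronaphthalen-2-ol | COc1cc2c(cc1O)[C@H](c1cc(OC)c(O)c(OC)c1)[C@@H](CO)[C@H](CO)C2 | intermediate
14 | [(1S,2R,3R)-7-hydroxy-1-(4-hydroxy-3,5-dimethoxyphenyl)-6-methoxy-1,2,3,4-tetrahydronaphthalene-2,3-diyl]bis(methylene) diacetate | COc1cc2c(cc1O)[C@H](c1cc(OC)c(O)c(OC)c1)[C@@H](COC(C)=O)[C@H](COC(C)=O)C2 | target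

**Step count**
Total steps: 6. Longest linear sequence: 6 (1 → 2 → 5 → 6 → 12 → 13 → 14).

**Steps most likely to fail**

Step 3 (Baeyer–Villiger desymmetrisation). The uncatalysed peracid oxidation of the strained ketone can compete and lower the ee. The fallback sets out from 5 and comes back at 6, and moves the stereo-defining event to an asymmetric hydrogenation. Compound 5 is oxidised without chiral control (m-CPBA, NaHCO3, CH2Cl2) to racemic 2-methoxy-4-[(5-oxooxolan-3-yl)methyl]phenyl 2,2-dimethylpropanoate F1. Its lithium enolate (LiN(i-Pr)2, THF, −78 °C) is selenenylated with PhSeBr to the trans α-phenylselanyl lactone F2. H2O2 (CH2Cl2, 0 °C) then gives, by selenoxide syn-elimination, the achiral butenolide 2-methoxy-4-[(5-oxo-2,5-dihydrofuran-3-yl)methyl]phenyl 2,2-dimethylpropanoate F3. Hydrogenation of F3 with Ru(OAc)2(BINAP) (antipode chosen for R), H2 (50 atm), MeOH returns 6.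

Step 4 (the new annulation). Soft enolisation of the lactone may be slow, and the ionised adduct may eliminate to the benzylidene lactone or be trapped intermolecularly. The fallback sets out from 6 and 7 and comes back at 12 by known stepwise chemistry. Compound 7 is benzylated (BnBr, K2CO3, DMF) to 4-(benzyloxy)-3,5-dimethoxybenzaldehyde F4. The lithium enolate of 6 (LiN(i-Pr)2, THF, −78 °C) adds to F4 to give the trans aldol adduct (3S,4R)-3-{[4-(benzyloxy)-3,5-dimethoxyphenyl](hydroxy)methyl}-4-[3-methoxy-4-(pivaloyloxy)benzyl]dihydrofuran-2(3H)-one F5 as a mixture of carbinol epimers. TFA in CH2Cl2 at 0 °C closes ring B to the all-trans 4′-O-benzyl ether of 12, F6. Hydrogenolysis (H2, Pd/C, EtOAc) gives 12.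

Step 6 (lipase diacetylation). The CH2OH group next to the aryl-bearing carbon is hindered and the reaction may stop at a monoacetate. The fallback sets out from 13 and comes back at 14. Compound 13 is peracetylated (Ac2O, pyridine, DMAP) to the tetraacetate F7. The two aryl acetates are then removed selectively by aminolysis with pyrrolidine (2.2 equiv, MeCN, 0 °C), which leaves the alkyl acetates and gives 14.

**Further compounds**
F1 | step 3 | racemic 2-methoxy-4-[(5-oxooxolan-3-yl)methyl]phenyl 2,2-dimethylpropanoate | O=C1CC(Cc2ccc(OC(=O)C(C)(C)C)c(OC)c2)CO1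
F2 | step 3 | racemic trans 2-methoxy-4-{[5-oxo-4-(phenylselanyl)oxolan-3-yl]methyl}phenyl 2,2-dimethylpropanoate | O=C1OCC(Cc2ccc(OC(=O)C(C)(C)C)c(OC)c2)C1[Se]c1ccccc1
F3 | step 3 | 2-methoxy-4-[(5-oxo-2,5-dihydrofuran-3-yl)methyl]phenyl 2,2-dimethylpropanoate | O=C1C=C(Cc2ccc(OC(=O)C(C)(C)C)c(OC)c2)CO1
F4 | step 4 | 4-(benzyloxy)-3,5-dimethoxybenzaldehyde | COc1cc(C=O)cc(OC)c1OCc1ccccc1
F5 | step 4 | (3S,4R)-3-{[4-(benzyloxy)-3,5-dimethoxyphenyl](hydroxy)methyl}-4-[3-methoxy-4-(pivaloyloxy)benzyl]dihydrofuran-2(3H)-one | COc1cc(cc(OC)c1OCc1ccccc1)C(O)[C@@H](C(=O)OC1)[C@H]1Cc1ccc(OC(=O)C(C)(C)C)c(OC)c1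
F6 | step 4 | (3aR,9S,9aR)-9-[4-(benzyloxy)-3,5-dimethoxyphenyl]-6-methoxy-1-oxo-1,3,3a,4,9,9a-hexahydronaphtho[2,3-c]furan-7-yl 2,2-dimethylpropanoate | COc1cc2c(cc1OC(=O)C(C)(C)C)[C@H](c1cc(OC)c(OCc3ccccc3)c(OC)c1)[C@@H](C(=O)OC3)[C@H]3C2
F7 | step 6 | [(1S,2R,3R)-7-acetoxy-1-(4-acetoxy-3,5-dimethoxyphenyl)-6-methoxy-1,2,3,4-tetrahydronaphthalene-2,3-diyl]bis(methylene) diacetate | COc1cc2c(cc1OC(C)=O)[C@H](c1cc(OC)c(OC(C)=O)c(OC)c1)[C@@H](COC(C)=O)[C@H](COC(C)=O)C2
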